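Ring A is disconnected across C1–C2 and C3–C4 into a 2-pyrone and a 1-methoxyalkyne. The run C4 (benzyl)–C5 (oxygen)–C6 (H)–C1 (chain) of ring A is already present as C3–C6 of a 3-benzyl-4-acyloxy-6-alkyl-2-pyrone grown from triacetic acid lactone; C2 (benzyl) and C3 (OMe) arrive with the alkyne. One thermal operation, [4+2] cycloaddition then loss of CO2, forms both bonds and aromatises the pentasubstituted ring with all six positions correctly filled. The diene precursor is the 4-pivaloyloxy pyrone bearing a 4-benzyloxybenzyl group at C3 and a 2-(3-benzyloxyphenyl)ethyl chain at C6; its partner is 1-methoxy-3-(4-benzyloxyphenyl)propyne.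

Key step: step 5

Remark on the chemistry: ring A is numbered C1 (CH2CH2 chain to ring B), C2 and C4 (4-hydroxybenzyl), C3 (OMe), C5 (OH), C6 (H). The pivalate is kept because it has no α-hydrogen and is hindered; the ynol ether is the methyl ether because it has no β-hydrogen; all three phenols travel as benzyl ethers and are released together at the end. The bridged cycloadduct of the key step is assumed to form as a racemate, which is without consequence because both of its stereocentres vanish in the same flask.

Step 1
Reactants: 1 triacetic acid lactone (4-hydroxy-6-methyl-2H-pyran-2-one); 2 3-benzyloxybenzyl bromide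
Product: 4 6-[2-(3-benzyloxyphenyl)ethyl]-4-hydroxy-2H-pyran-2-one, via dilithium dianion 3 (not isolated)
Conditions: LDA (2.3 equiv), THF/DMPU, −78 °C; then 2, −78 → −20 °C; 1 M HCl work-up
Reagents that add atoms: none
Why: The base removes first the acidic 4-OH proton and then a proton of the 6-methyl group, and the vinylogous dianion 3 reacts at its more basic carbon terminus with the benzylic bromide in an SN2 step (γ-alkylation of a 1,3-dicarbonyl dianion).

Step 2
Reactants: 4 6-[2-(3-benzyloxyphenyl)ethyl]-4-hydroxy-2H-pyran-2-one; 5 4-benzyloxybenzaldehyde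
Product: 7 3-(4-benzyloxybenzyl)-6-[2-(3-benzyloxyphenyl)ethyl]-4-hydroxy-2H-pyran-2-one, via alkylidene pyrandione 6 (not isolated)
Conditions: diethyl 2,6-dimethyl-1,4-dihydropyridine-3,5-dicarboxylate (Hantzsch ester, 1.1 equiv), L-proline (20 mol%), CH2Cl2, 25 °C
Reagents that add atoms: none
Why: Proline-catalysed Knoevenagel condensation at C3 gives the strongly electrophilic alkylidene 6, which should be reduced at once by conjugate hydride transfer from the dihydropyridine before a second pyrone can add (organocatalytic three-component reductive alkylation); no stereocentre is formed.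

Step 3
Reactants: 7 3-(4-benzyloxybenzyl)-6-[2-(3-benzyloxyphenyl)ethyl]-4-hydroxy-2H-pyran-2-one
Product: 8 3-(4-benzyloxybenzyl)-6-[2-(3-benzyloxyphenyl)ethyl]-2-oxo-2H-pyran-4-yl pivalate
Conditions: PivCl (1.2 equiv), Et3N (1.5 equiv), DMAP (5 mol%), CH2Cl2, 0 °C → 25 °C
Reagents that add atoms: pivaloyl chloride, CC(C)(C)C(=O)Cl
Why: The vinylogous acid is acylated on O4 by the acyl chloride under nucleophilic catalysis (O-acylation), and because C3 is already substituted no O-to-C acyl migration can follow.

Step 4
Reactants: 9 chloroacetaldehyde dimethyl acetal (2-chloro-1,1-dimethoxyethane); 10 4-benzyloxybenzyl chloride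
Product: 12 1-methoxy-3-(4-benzyloxyphenyl)prop-1-yne, via lithium methoxyacetylide 11 (not isolated)
Conditions: Et2NH/n-BuLi (3.0 equiv LiNEt2), THF, 0 °C; then DMPU, 10 (0.7 equiv), Bu4NI (10 mol%), −78 → 0 °C; cold pH 7 buffer; Et3N-deactivated silica
Reagents that add atoms: none
Why: Twofold elimination (methanol, then HCl) and deprotonation of the chloroacetal by LiNEt2 gives acetylide 11, whose SN2 alkylation by the activated benzylic chloride in a dipolar co-solvent is the standard entry to 1-alkoxy-1-alkynes (acetylide alkylation); the halide is limiting and the quench is cold and neutral to spare the acid-sensitive ynol ether.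

Step 5
Reactants: 8 3-(4-benzyloxybenzyl)-6-[2-(3-benzyloxyphenyl)ethyl]-2-oxo-2H-pyran-4-yl pivalate; 12 1-methoxy-3-(4-benzyloxyphenyl)prop-1-yne
Product: 14 2,4-bis(4-benzyloxybenzyl)-5-[2-(3-benzyloxyphenyl)ethyl]-3-methoxyphenyl pivalate, via bridged lactone cycloadduct 13 (not isolated)
Conditions: 12 (3 equiv), BHT (5 mol%), mesitylene (1 M), sealed tube, 160 °C
Reagents that add atoms: none
Why: Proposed new method: the ynol ether and the pyrone should combine in an asynchronous, polarity-matched [4+2] cycloaddition in which the nucleophilic alkyne carbon (the benzyl-bearing one, β to oxygen) attacks electrophilic pyrone C6 while the methoxy-bearing carbon closes onto C3, and the bridged lactone 13 then expels CO2 by retro-[4+2] at the reaction temperature to give the arene. The closest known reaction type is the thermal cycloaddition of 2-pyrones with ynamines or electron-poor alkynes followed by CO2 extrusion, which has not been shown for a 3,6-dialkyl-4-acyloxy-2-pyrone paired with an alkoxyalkyne. Ring A is closed by an intermolecular [4+2] between the four-carbon diene C3–C6 of the pyrone and the two alkyne carbons, forming C1–C2 and C3–C4 of ring A, and the bicycle is unlocked by cycloreversion. The two bridgehead stereocentres of 13 are fixed relative to each other by the bicyclic frame and are both erased on aromatisation, so no stereocontrol is required. The selectivity needed is regiochemical, and it is secured by the polarity of both partners: C6 is the electrophilic diene terminus (vinylogous to the lactone carbonyl, with the acyloxy group withdrawing rather than donating), C3 is the enolate-like terminus, and the alkyne is polarised by oxygen in the complementary sense. Reactivity, not orientation, is the weak point, which is why the alkyne is used in excess at high concentration and why both partners are built without a hydrogen that would allow thermal ketene formation (the pivalate has no α-hydrogen, the methyl ynol ether no β-hydrogen).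

Step 6
Reactants: 14 2,4-bis(4-benzyloxybenzyl)-5-[2-(3-benzyloxyphenyl)ethyl]-3-methoxyphenyl pivalate
Product: 15 2,4-bis(4-benzyloxybenzyl)-5-[2-(3-benzyloxyphenyl)ethyl]-3-methoxyphenol
Conditions: NaOMe (2 equiv), MeOH/THF, 25 → 40 °C; 1 M HCl quench
Reagents that add atoms: none
Why: Methoxide attacks the ester carbonyl and expels the phenoxide (transesterification of an aryl ester), while the benzyl and methyl ethers are inert to base.

Step 7
Reactants: 15 2,4-bis(4-benzyloxybenzyl)-5-[2-(3-benzyloxyphenyl)ethyl]-3-methoxyphenol
Product: 16 bulbocodin C, 2,4-bis(4-hydroxybenzyl)-5-[2-(3-hydroxyphenyl)ethyl]-3-methoxyphenol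
Conditions: H2 (1 atm), 10% Pd/C, EtOAc/MeOH, 25 °C
Reagents that add atoms: none
Why: Heterogeneous hydrogenolysis cleaves the three benzylic C–O bonds of the aryl benzyl ethers, whereas the diarylmethane and bibenzyl C–C bonds and the aryl methyl ether should survive at this pressure and temperature.

Compound list
1 | triacetic acid lactone (4-hydroxy-6-methyl-2H-pyran-2-one) | CC1=CC(O)=CC(=O)O1 | starting material
2 | 3-benzyloxybenzyl bromide | BrCc1cccc(OCc2ccccc2)c1 | starting material
3 | dilithium dianion of triacetic acid lactone (4-oxide, 6-methylide; formed in the flask) | [Li+].[Li+].[CH2-]C1=CC([O-])=CC(=O)O1 | intermediate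
4 | 6-[2-(3-benzyloxyphenyl)ethyl]-4-hydroxy-2H-pyran-2-one | O=C1OC(CCc2cccc(OCc3ccccc3)c2)=CC(O)=C1 | intermediate
5 | 4-benzyloxybenzaldehyde | O=Cc1ccc(OCc2ccccc2)cc1 | starting material
6 | 3-(4-benzyloxybenzylidene)-6-[2-(3-benzyloxyphenyl)ethyl]-2H-pyran-2,4(3H)-dione (formed in the flask; alkene geometry undefined, the double bond is reduced at once) | O=C1OC(CCc2cccc(OCc3ccccc3)c2)=CC(=O)C1=Cc1ccc(OCc2ccccc2)cc1 | intermediate
7 | 3-(4-benzyloxybenzyl)-6-[2-(3-benzyloxyphenyl)ethyl]-4-hydroxy-2H-pyran-2-one | O=C1OC(CCc2cccc(OCc3ccccc3)c2)=CC(O)=C1Cc1ccc(OCc2ccccc2)cc1 | intermediate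
8 | 3-(4-benzyloxybenzyl)-6-[2-(3-benzyloxyphenyl)ethyl]-2-oxo-2H-pyran-4-yl pivalate | O=C1OC(CCc2cccc(OCc3ccccc3)c2)=CC(OC(=O)C(C)(C)C)=C1Cc1ccc(OCc2ccccc2)cc1 | intermediate
9 | chloroacetaldehyde dimethyl acetal (2-chloro-1,1-dimethoxyethane) | COC(CCl)OC | starting material
10 | 4-benzyloxybenzyl chloride | ClCc1ccc(OCc2ccccc2)cc1 | starting material
11 | lithium methoxyacetylide (formed in the flask) | [Li+].[C-]#COC | intermediate
12 | 1-methoxy-3-(4-benzyloxyphenyl)prop-1-yne | COC#CCc1ccc(OCc2ccccc2)cc1 | intermediate
13 | 4,7-bis(4-benzyloxybenzyl)-1-[2-(3-benzyloxyphenyl)ethyl]-8-methoxy-3-oxo-2-oxabicyclo[2.2.2]octa-5,7-dien-5-yl pivalate (formed in the flask; racemic, one enantiomer drawn, bridgeheads mutually fixed by the bicycle) | O=C1O[C@]2(CCc3cccc(OCc4ccccc4)c3)C=C(OC(=O)C(C)(C)C)[C@@]1(Cc5ccc(OCc6ccccc6)cc5)C(OC)=C2Cc7ccc(OCc8ccccc8)cc7 | intermediate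
14 | 2,4-bis(4-benzyloxybenzyl)-5-[2-(3-benzyloxyphenyl)ethyl]-3-methoxyphenyl pivalate | COc1c(Cc2ccc(OCc3ccccc3)cc2)c(OC(=O)C(C)(C)C)cc(CCc2cccc(OCc3ccccc3)c2)c1Cc1ccc(OCc2ccccc2)cc1 | intermediate
15 | 2,4-bis(4-benzyloxybenzyl)-5-[2-(3-benzyloxyphenyl)ethyl]-3-methoxyphenol | COc1c(Cc2ccc(OCc3ccccc3)cc2)c(O)cc(CCc2cccc(OCc3ccccc3)c2)c1Cc1ccc(OCc2ccccc2)cc1 | intermediate
16 | bulbocodin C, 2,4-bis(4-hydroxybenzyl)-5-[2-(3-hydroxyphenyl)ethyl]-3-methoxyphenol (no stereocentre) | COc1c(Cc2ccc(O)cc2)c(O)cc(CCc2cccc(O)c2)c1Cc1ccc(O)cc1 | target

Total step count: 7 (steps 1–7).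
Longest linear sequence: 6 steps (steps 1, 2, 3, 5, 6, 7 from triacetic acid lactone); step 4 is a one-step side branch.

Steps most likely to fail

Step 5 (bears the label). The cycloaddition may be slower than thermal oligomerisation or adventitious hydration of the ynol ether, so that the alkyne is consumed while the pyrone is recovered; bond formation in the opposite orientation is the less likely failure. The fallback is a Danheiser benzannulation of a cyclobutenone with the same alkynyl ether, which is known chemistry; it sets out from 12 and comes back at 15, so that steps 5 and 6 and the pyrone branch are bypassed. [2+2] Cycloaddition of 12 with ketene F1 (from pyrolysis of acetone, passed into a CH2Cl2 solution of 12 at 0 °C) should give 2-(4-benzyloxybenzyl)-3-methoxycyclobut-2-en-1-one F2, the ketene carbonyl carbon bonding to the benzyl-bearing alkyne carbon. Addition of 2-(3-benzyloxyphenyl)ethylmagnesium bromide F3 (from commercial 1-(benzyloxy)-3-(2-bromoethyl)benzene and Mg in THF) to the carbonyl group of F2 at −78 °C gives the tertiary carbinol 2-(4-benzyloxybenzyl)-1-[2-(3-benzyloxyphenyl)ethyl]-3-methoxycyclobut-2-en-1-ol F4. On work-up with dilute HCl this loses methanol with allylic transposition to give 2-(4-benzyloxybenzyl)-3-[2-(3-benzyloxyphenyl)ethyl]cyclobut-2-en-1-one F5. Heating F5 with a second portion of 12 in toluene at 80–110 °C should deliver phenol 15 directly. The pericyclic cascade of this benzannulation (four-electron ring opening, [2+2] addition, second ring opening, six-electron closure, tautomerisation) puts the cyclobutenone carbonyl at C5 and the alkyne carbons at C4 and C3. Cyclobutenone C2, C3 and C4 become C2, C1 and C6 of ring A.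

Step 4. The liberated diethylamine and lithium methoxide can capture the benzylic chloride in competition with C-alkylation, residual base can isomerise the aryl–propargyl product to an allenyl ether, and the ynol ether can hydrate to a methyl ester during work-up. The fallback generates the acetylide without amine and replaces the SN2 alkylation by a palladium-catalysed sp–sp3 coupling; it sets out from 10 and comes back at 12. Trichloroethylene with KH and methanol in THF gives (E)-1,2-dichloro-1-methoxyethene F6, and two equivalents of n-BuLi at −78 °C convert F6 into 11 free of amine and alkoxide. Transmetalation with ZnBr2 gives methoxyethynylzinc bromide F7, and Negishi coupling of F7 with 10 under PdCl2(DPEphos) catalysis in THF at 25 °C should give 12 under essentially non-basic conditions.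

Step 1. Incomplete formation of the sparingly soluble dianion leads to O- or C3-benzylation of the monoanion, and proton transfer from product to dianion leads to double alkylation on the side chain. The fallback assembles the pyrone de novo from an open-chain 3,5-diketo ester; it sets out from 2 and comes back at 4. Alkylation of N-methoxy-N-methylacetamide (LDA, THF, −78 °C) with 2 gives the Weinreb amide N-methoxy-N-methyl-3-(3-benzyloxyphenyl)propanamide F8. Acylation of doubly deprotonated methyl acetoacetate (NaH then n-BuLi, THF, 0 °C) by F8 gives methyl 7-(3-benzyloxyphenyl)-3,5-dioxoheptanoate F9, and lactonisation of F9 with DBU in toluene at reflux gives 4.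

Further compounds
F1 | step 5 | ketene | C=C=O
F2 | step 5 | 2-(4-benzyloxybenzyl)-3-methoxycyclobut-2-en-1-one | COC1=C(Cc2ccc(OCc3ccccc3)cc2)C(=O)C1
F3 | step 5 | 2-(3-benzyloxyphenyl)ethylmagnesium bromide | Br[Mg]CCc1cccc(OCc2ccccc2)c1
F4 | step 5 | 2-(4-benzyloxybenzyl)-1-[2-(3-benzyloxyphenyl)ethyl]-3-methoxycyclobut-2-en-1-ol (racemic) | COC1=C(Cc2ccc(OCc3ccccc3)cc2)C(O)(CCc2cccc(OCc3ccccc3)c2)C1
F5 | step 5 | 2-(4-benzyloxybenzyl)-3-[2-(3-benzyloxyphenyl)ethyl]cyclobut-2-en-1-one | O=C1CC(CCc2cccc(OCc3ccccc3)c2)=C1Cc1ccc(OCc2ccccc2)cc1
F6 | step 4 | (E)-1,2-dichloro-1-methoxyethene | CO/C(Cl)=C\Cl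
F7 | step 4 | methoxyethynylzinc bromide | COC#C[Zn]Br
F8 | step 1 | N-methoxy-N-methyl-3-(3-benzyloxyphenyl)propanamide | CON(C)C(=O)CCc1cccc(OCc2ccccc2)c1
F9 | step 1 | methyl 7-(3-benzyloxyphenyl)-3,5-dioxoheptanoate | COC(=O)CC(=O)CC(=O)CCc1cccc(OCc2ccccc2)c1
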